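**Retrosynthetic overview**
- The strategy rests on the two aroyl rings: in each, the phenol oxygen on C4' is para to the ketone-bearing carbon C1', and C3' and C5' (both ortho to that oxygen) carry bromine. An ester on that oxygen therefore has only the para C–H left to receive the acyl group.
- Target ⇒ (cleavage of the two methyl ethers on the C3/C4 aryl rings) 2,5-bis(aroyl) dimethyl ether ⇒ (double para-Fries shift, both ketone C–aryl bonds) bis(2,6-dibromophenyl) 3,4-diarylpyrrole-2,5-dicarboxylate.
- Diester ⇒ pyrrole-2,5-dicarboxylic acid + 2,6-dibromophenol. Diacid ⇒ two molecules of 3-(3,5-dibromo-4-methoxyphenyl)pyruvic acid (oxidative coupling of the benzylic carbons, then Paal–Knorr closure with ammonia).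
- Pyruvic acid ⇒ 3,5-dibromo-4-methoxybenzaldehyde (azlactone route). The pyrrole is the only ring formed (step 3); the four benzene rings are bought with all eight bromines in place, so no halogenation is needed.

Key step: step 5

Remark: 3,5-dibromo-4-methoxybenzaldehyde is taken as a catalogue compound; keto acid 4 is drawn as the ketone although it should exist largely as its enol, and diketone 5 should form as a meso/racemic mixture whose diastereomers converge on the same pyrrole.

**Step 1**
Reactants: 1 3,5-dibromo-4-methoxybenzaldehyde; 2 N-acetylglycine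
Product: 3 (Z)-4-(3,5-dibromo-4-methoxybenzylidene)-2-methyl-1,3-oxazol-5(4H)-one
Conditions: NaOAc, Ac2O, 110 °C
Reagents that add atoms: none
Why: Erlenmeyer–Plöchl azlactone synthesis, a cyclodehydration of the acylglycine followed by Perkin-type condensation with the non-enolisable aldehyde, which should give the thermodynamic Z alkene (aryl syn to the ring nitrogen).

**Step 2**
Reactants: 3 (Z)-4-(3,5-dibromo-4-methoxybenzylidene)-2-methyl-1,3-oxazol-5(4H)-one
Product: 4 3-(3,5-dibromo-4-methoxyphenyl)-2-oxopropanoic acid
Conditions: 3 M aq HCl, AcOH, reflux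
Reagents that add atoms: water, O
Why: Acid hydrolysis of an azlactone opens the lactone and cleaves the enamide to the α-keto acid (the classical arylpyruvic acid synthesis), and the aryl bromides and the methyl ether should be inert to hot dilute HCl.

**Step 3**
Reactants: 4 3-(3,5-dibromo-4-methoxyphenyl)-2-oxopropanoic acid (2 equiv)
Product: 6 3,4-bis(3,5-dibromo-4-methoxyphenyl)-1H-pyrrole-2,5-dicarboxylic acid, via 3,4-bis(3,5-dibromo-4-methoxyphenyl)-2,5-dioxohexanedioic acid 5 (not isolated)
Conditions: LiN(SiMe3)2 (2.1 equiv), THF, −78 °C; I2 (0.5 equiv), −78 °C to rt; then NH3 (7 M in MeOH, excess), rt to 50 °C; aq HCl work-up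
Reagents that add atoms: ammonia, N
Why: The amide base should form the carboxylate enolate dianion without bromine–lithium exchange, iodine couples two enolates at their benzylic carbons (biomimetic oxidative dimerisation of arylpyruvates) to the 1,4-diketone 5, and ammonia closes it by Paal–Knorr condensation to the aromatic pyrrole.

**Step 4**
Reactants: 6 3,4-bis(3,5-dibromo-4-methoxyphenyl)-1H-pyrrole-2,5-dicarboxylic acid; 7 2,6-dibromophenol (2.2 equiv)
Product: 9 bis(2,6-dibromophenyl) 3,4-bis(3,5-dibromo-4-methoxyphenyl)-1H-pyrrole-2,5-dicarboxylate, via 3,4-bis(3,5-dibromo-4-methoxyphenyl)-1H-pyrrole-2,5-dicarbonyl dichloride 8 (not isolated)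
Conditions: (COCl)2, DMF (cat.), CH2Cl2, 0 °C to rt, evaporate; then 7, Et3N, DMAP (cat.), CH2Cl2, 0 °C to rt
Reagents that add atoms: none
Why: Acid chloride formation (the fully substituted pyrrole offers no ring carbon to the Vilsmeier species) followed by DMAP-catalysed acylation of the acidic phenol as its ammonium phenoxide should overcome the hindrance on both partners.

**Step 5**
Reactants: 9 bis(2,6-dibromophenyl) 3,4-bis(3,5-dibromo-4-methoxyphenyl)-1H-pyrrole-2,5-dicarboxylate
Product: 10 2,5-bis(3,5-dibromo-4-hydroxybenzoyl)-3,4-bis(3,5-dibromo-4-methoxyphenyl)-1H-pyrrole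
Conditions: TfOH (neat, concentrated), 0 °C to rt (to 45 °C only if the second shift stalls); poured onto ice
Reagents that add atoms: none
Why: Protonation of each ester carbonyl by TfOH should ionise the C(=O)–O bond to a pyrrol-2-yl acylium ion, stabilised by the ring nitrogen, and free 2,6-dibromophenol 7, and the acylium ion then attacks the para carbon of 7 in an electrophilic aromatic substitution that forms the ketone C–aryl bond and returns the phenol OH, once on each side of the pyrrole. The closest known reaction type is the Brønsted-acid Fries rearrangement of aryl aroates, which for 2,6-dihalophenyl esters leads to 4-hydroxy-3,5-dihalophenyl ketones. No ring is closed and no stereocenter is formed. The step needs regioselectivity on the phenol and chemoselectivity against the C3 and C4 aryl rings: the two bromines occupy both ortho carbons of the phenol, so only the oxygen-activated para carbon is open. Closure onto a C3 or C4 aryl ring to an indeno-fused five-membered ketone is a conceivable leak that ring strain alone would not exclude; it should be held back because the only free carbons of those rings are meta to methoxy and ortho/para to bromine and hence deactivated, because the nitrogen-stabilised acylium ion is a selective electrophile, and because the neighbouring aryl rings twist each other out of the pyrrole plane that such a closure requires. Running the reaction concentrated and cold should keep bimolecular capture by 7 ahead of this closure and of acid-induced bromine migration.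

**Step 6**
Reactants: 10 2,5-bis(3,5-dibromo-4-hydroxybenzoyl)-3,4-bis(3,5-dibromo-4-methoxyphenyl)-1H-pyrrole
Product: 11 2,5-bis(3,5-dibromo-4-hydroxybenzoyl)-3,4-bis(3,5-dibromo-4-hydroxyphenyl)-1H-pyrrole (target)
Conditions: BBr3 (excess), CH2Cl2, −78 °C to rt; then H2O
Reagents that add atoms: none
Why: Lewis-acid ether cleavage, in which boron binds the ether oxygen and bromide removes the methyl group by SN2, should proceed readily on the out-of-plane methoxy groups between two bromines while the diaryl ketones, aryl bromides and pyrrole are inert; the excess allows for complexation by the two phenols and two ketones.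

**Compound list**
1 | 3,5-dibromo-4-methoxybenzaldehyde | COc1c(Br)cc(C=O)cc1Br | starting material
2 | N-acetylglycine | CC(=O)NCC(=O)O | starting material
3 | (Z)-4-(3,5-dibromo-4-methoxybenzylidene)-2-methyl-1,3-oxazol-5(4H)-one | CC1=N/C(=C\c2cc(Br)c(OC)c(Br)c2)C(=O)O1 | intermediate
4 | 3-(3,5-dibromo-4-methoxyphenyl)-2-oxopropanoic acid | COc1c(Br)cc(CC(=O)C(=O)O)cc1Br | intermediate
5 | 3,4-bis(3,5-dibromo-4-methoxyphenyl)-2,5-dioxohexanedioic acid (meso/racemic mixture, not isolated) | OC(=O)C(=O)C(c1cc(Br)c(OC)c(Br)c1)C(c1cc(Br)c(OC)c(Br)c1)C(=O)C(=O)O | intermediate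
6 | 3,4-bis(3,5-dibromo-4-methoxyphenyl)-1H-pyrrole-2,5-dicarboxylic acid | OC(=O)c1[nH]c(C(=O)O)c(-c2cc(Br)c(OC)c(Br)c2)c1-c1cc(Br)c(OC)c(Br)c1 | intermediate
7 | 2,6-dibromophenol | Oc1c(Br)cccc1Br | starting material
8 | 3,4-bis(3,5-dibromo-4-methoxyphenyl)-1H-pyrrole-2,5-dicarbonyl dichloride (not isolated) | O=C(Cl)c1[nH]c(C(=O)Cl)c(-c2cc(Br)c(OC)c(Br)c2)c1-c1cc(Br)c(OC)c(Br)c1 | intermediate
9 | bis(2,6-dibromophenyl) 3,4-bis(3,5-dibromo-4-methoxyphenyl)-1H-pyrrole-2,5-dicarboxylate | O=C(Oc1c(Br)cccc1Br)c1[nH]c(C(=O)Oc2c(Br)cccc2Br)c(-c2cc(Br)c(OC)c(Br)c2)c1-c1cc(Br)c(OC)c(Br)c1 | intermediate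
10 | 2,5-bis(3,5-dibromo-4-hydroxybenzoyl)-3,4-bis(3,5-dibromo-4-methoxyphenyl)-1H-pyrrole | O=C(c1cc(Br)c(O)c(Br)c1)c1[nH]c(C(=O)c2cc(Br)c(O)c(Br)c2)c(-c2cc(Br)c(OC)c(Br)c2)c1-c1cc(Br)c(OC)c(Br)c1 | intermediate
11 | 2,5-bis(3,5-dibromo-4-hydroxybenzoyl)-3,4-bis(3,5-dibromo-4-hydroxyphenyl)-1H-pyrrole | O=C(c1cc(Br)c(O)c(Br)c1)c1[nH]c(C(=O)c2cc(Br)c(O)c(Br)c2)c(-c2cc(Br)c(O)c(Br)c2)c1-c1cc(Br)c(O)c(Br)c1 | target

**Total step count:** 6
**Longest linear sequence:** 6 steps (from 1)

**Steps most likely to fail**

1. Step 5 (double Fries shift). What may go wrong: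
 - acid-induced migration or loss of bromine on the phenol ring;
 - intramolecular acylation of a C3 or C4 aryl ring;
 - stalling after the first shift, because the protonated ketone disfavours the second ionisation.

 Fallback: the route is left at diacid 6. Double decarboxylation in hot 2-aminoethanol should give 3,4-bis(3,5-dibromo-4-methoxyphenyl)-1H-pyrrole F1. Friedel–Crafts acylation of both free α-carbons with 3,5-dibromo-4-methoxybenzoyl chloride F2 (from 3,5-dibromo-4-methoxybenzoic acid and SOCl2) under AlCl3 in warm 1,2-dichloroethane should give 2,5-bis(3,5-dibromo-4-methoxybenzoyl)-3,4-bis(3,5-dibromo-4-methoxyphenyl)-1H-pyrrole F3. BBr3 in CH2Cl2 would then cleave all four ethers, and the route is rejoined at target 11.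

2. Step 3 (oxidative dimerisation and ring closure). What may go wrong:
 - poor C–C coupling of the electron-poor, sparingly soluble dianion, with over-oxidation instead;
 - incomplete condensation of the hindered diketone with ammonia.

 Fallback: the route is left at aldehyde 1. Benzoin condensation (thiazolium salt, Et3N, EtOH) should give 1,2-bis(3,5-dibromo-4-methoxyphenyl)-2-hydroxyethan-1-one F4. Oxidation (Cu(OAc)2 cat., NH4NO3, aq AcOH) should give 1,2-bis(3,5-dibromo-4-methoxyphenyl)ethane-1,2-dione F5. Hinsberg condensation of F5 with dimethyl N-acetyliminodiacetate F6 (from dimethyl iminodiacetate and Ac2O) under NaOMe in MeOH, followed by aq NaOH and acidification, should build the pyrrole ring from the other side; the route is rejoined at diacid 6.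

3. Step 4 (double esterification). What may go wrong:
 - sluggish O-acylation by the hindered, weakly nucleophilic phenoxide, which leaves time for acylation at the pyrrole nitrogen of a second molecule and oligomer formation;
 - hydrolysis of the dichloride back to the acid.

 Fallback: the route is left at dichloride 8, which is dissolved together with 7 in neat TfOH. Under acid the pyrrole nitrogen is not nucleophilic, and the known TfOH-promoted acylation of phenols with acyl chlorides should deliver the para-hydroxyaryl ketone directly, with ester 9 only a transient species. The route is rejoined at ketone 10, and no new compound is made (F0).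

**Further compounds**
F1 | step 5 | 3,4-bis(3,5-dibromo-4-methoxyphenyl)-1H-pyrrole | COc1c(Br)cc(cc1Br)-c1c[nH]cc1-c1cc(Br)c(OC)c(Br)c1
F2 | step 5 | 3,5-dibromo-4-methoxybenzoyl chloride | COc1c(Br)cc(C(=O)Cl)cc1Br
F3 | step 5 | 2,5-bis(3,5-dibromo-4-methoxybenzoyl)-3,4-bis(3,5-dibromo-4-methoxyphenyl)-1H-pyrrole | O=C(c1cc(Br)c(OC)c(Br)c1)c1[nH]c(C(=O)c2cc(Br)c(OC)c(Br)c2)c(-c2cc(Br)c(OC)c(Br)c2)c1-c1cc(Br)c(OC)c(Br)c1
F4 | step 3 | 1,2-bis(3,5-dibromo-4-methoxyphenyl)-2-hydroxyethan-1-one (racemic) | COc1c(Br)cc(cc1Br)C(O)C(=O)c1cc(Br)c(OC)c(Br)c1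
F5 | step 3 | 1,2-bis(3,5-dibromo-4-methoxyphenyl)ethane-1,2-dione | COc1c(Br)cc(cc1Br)C(=O)C(=O)c1cc(Br)c(OC)c(Br)c1
F6 | step 3 | dimethyl N-acetyliminodiacetate | COC(=O)CN(C(C)=O)CC(=O)OC
F0 | step 4 | none | none
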